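With a small charge I wanted the fate of the open intermediate reckoned before any flask was heated.

| flask | starting material | partner A | partner B | protic impurity | temperature | time | remark |
|---|---|---|---|---|---|---|---|
| gamma | 0.10 M | 2.00 equiv | 1.30 equiv | 0.0200 M | 65 °C | 40 min |  |
| theta | 0.10 M | 2.00 equiv | 1.30 equiv | 0.0200 M | 35 °C | 40 min |  |
| epsilon | 0.10 M | 2.00 equiv | 1.30 equiv | 0.0200 M |  | 40 min | at 65 °C until 12 min, from then on at 35 °C |

* the flask with the highest amount of open intermediate, in percent of the starting material charged ("all alike" if they lie within 1.5 percentage points) (gamma / theta / epsilon / all alike)
* final open intermediate, as a percentage of the starting material charged, in gamma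
* final open intermediate, as a percentage of the starting material charged, in theta
* final open intermediate, as a percentage of the starting material charged, in epsilon

- all constants are for 35 °C and move with temperature by the activation energies

    open intermediate + second intermediate → product (k1 = 0.0080 M⁻¹ s⁻¹, Ea1 = 70.0 kJ mol⁻¹)
    partner B + partner A → second intermediate (k2 = 0.026 M⁻¹ s⁻¹, Ea2 = 71.0 kJ mol⁻¹)
    starting material + partner B → open intermediate (k3 = 0.21 M⁻¹ s⁻¹, Ea3 = 44.0 kJ mol⁻¹)
    starting material + protic impurity → quenched substrate (k4 = 0.26 M⁻¹ s⁻¹, Ea4 = 43.0 kJ mol⁻¹)
    (constants at 35 °C)

Partner B feeds two routes: with starting material it gives the open intermediate, and with partner A it gives the second intermediate. The two intermediates then couple to product. So the second intermediate sets the open intermediate's pseudo-first-order lifetime, and I asked what level of it makes that lifetime equal the time available: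

crossing level = one over (coupling constant × time) = 0.0521 M

This crossing level held for the full time at 35 °C. Above it, more than one lifetime fits into the time; below it, less than one does.

Temperature came first. Coupling speeds up 11 times on going to 65 °C, so the crossing level in gamma falls to 0.00461 M.

Partner B came next. At the start of theta, starting material takes partner B 4.0 times as fast as partner A does, so I served starting material first. I let the impurity remove its full 0.0200 M. That gave 0.0800 M of open intermediate and 0.0500 M of second intermediate, close to the crossing level. Coupling takes both alike, so their difference of 0.0300 M stays, and for theta:

open/second at the end = (0.0800 M/0.0500 M) × exp(0.0300 M × 0.0080 M⁻¹ s⁻¹ × 40 min) = 2.85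

open left = difference × ratio/(ratio minus one) = 46.2 % of the charge

In gamma my level stood about ten times above the crossing, but with my split the difference of 0.0300 M would still stay. The partner A route has the higher activation energy, 71.0 kJ mol⁻¹ against 44.0 kJ mol⁻¹, so I expected heat to move partner B towards second intermediate and shrink that difference. Only then could little open intermediate remain in gamma.

Time came last. After the change in epsilon, 28.0 min remained in the cold. The crossing level for that stretch is 0.0744 M, above even my starting level. So I expected the open intermediate to lose less than one lifetime's worth after the change.

Cutting partner B to 0.330 equiv in a theta flask, the same split leaves about 0.00655 M of second intermediate, far below the crossing.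

The forecast named theta, with 3 % in gamma, 44 % in theta and 9.5 % in epsilon, a theta figure below my 46.2 %; its ground: “The slow coupling then follows mixed second-order kinetics”.

The simulation put theta highest, with 3.50 % in gamma, 44.9 % in theta and 9.95 % in epsilon.

In epsilon at 12.0 min, partner B stood at 0 % of its charge, open intermediate at 11.8 % and second intermediate at 0.0136 M, well below the cold crossing of 0.0744 M. Coupling went on slowly through the cold stretch, and open intermediate reached 9.95 % at 40.0 min. In the theta neighbour with 0.330 equiv of partner B, second intermediate ended at 0.00518 M, below the crossing of 0.0521 M. That flask held 22.2 % open intermediate and 2.83 % product at 40.0 min.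

The constants used here were drawn at random within sensible limits; the result is computed.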